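**Retrosynthetic overview**
1. The seven-membered ring that lacks the exocyclic methylene is read as a five-carbon arc (bridge CH2 – bridgehead =C – CH2 – CH2 – ring carbon of the C=C(CH3) unit) plus the two adjacent methines (the CH bearing the C(=CH2) carbon and the CH shared with the cyclohexene).
2. Enabling feature: a temporary bond between the bridge CH2 and the cyclohexene sp2 carbon turns that arc into a cyclopent-2-enone (its C=O is the future bridgehead alkene carbon) and the two methines into an E-alkene. The tetrasubstituted C=C(CH3) of the target marks where this bond can be cut again, by a radical on the methyl-bearing carbon.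
3. Key disconnection: intramolecular enone–alkene [2+2] photocycloaddition of a monocyclic cyclopentenone that carries a four-atom tether. It closes the six-membered ring and a cyclobutane and sets both ring-fusion methines.
4. Ring order: cyclopentenone (temporary, bought) → cyclohexane + cyclobutane (step 8) → seven-membered ring with the future bridgehead alkene by RCM on the fused photoadduct (step 11) → bicyclo[4.4.1]undecene and cyclohexene C=C by radical cleavage of the temporary bond (step 14).
5. The acyclic photosubstrate comes from (S)-citronellal, methyl vinyl ketone, a C2 Wittig reagent and 3-bromocyclopent-2-enone.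

Key step: step 8

Remark on the chemistry: the carbinol carbon made in step 6 forms as both epimers. They are carried together (this centre is left undefined in the SMILES of 11–19) because it becomes sp2 in step 14.
Abbreviations: Rp = (2S)-6-methylhept-5-en-2-yl; Rh = (2S,5E)-7-hydroxy-6-methylhept-5-en-2-yl; Rs = (2S,5E)-7-[(tert-butyldiphenylsilyl)oxy]-6-methylhept-5-en-2-yl. Compounds 13–16 use tricyclo[5.4.0.0^1,5]undecane numbering (C1 quaternary, C4 the cyclopentane carbon bearing C=O or =CH2, C5/C6/C7 cyclobutane CH, C8 bears Rs, C11 carbinol carbon).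

Step 1
Reactants: 1 (S)-citronellal; 2 methyl vinyl ketone
Product: 3 (2S)-2-Rp-5-oxohexanal
Conditions: (S)-2-[methoxy(diphenyl)methyl]pyrrolidine (5 mol%), ethyl 3,4-dihydroxybenzoate (20 mol%), neat, 4 °C
Reagents that add atoms: none
Why: Enamine-catalysed Michael addition of an aldehyde to an enone; the E-enamine is shielded on one face by the diphenyl(methoxy)methyl group, so the enone should add to the open face and set the new α-centre as (S) under catalyst control, the citronellal centre being untouched.

Step 2
Reactants: 3 (2S)-2-Rp-5-oxohexanal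
Product: 4 methyl (2E,4S)-4-Rp-7-oxooct-2-enoate
Conditions: Ph3P=CHCO2Me, CH2Cl2, 0 °C to rt
Reagents that add atoms: methyl (triphenylphosphoranylidene)acetate COC(=O)C=P(c1ccccc1)(c1ccccc1)c1ccccc1
Why: Wittig olefination with a stabilised ylide reacts only with the aldehyde (not the methyl ketone), gives the E-enoate and is mild enough to leave the α-stereocentre intact.

Step 3
Reactants: 4 methyl (2E,4S)-4-Rp-7-oxooct-2-enoate
Product: 5 methyl (2E,4S)-4-Rh-7-oxooct-2-enoate
Conditions: SeO2 (0.3 equiv), t-BuOOH (3 equiv), salicylic acid (0.1 equiv), CH2Cl2, rt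
Reagents that add atoms: selenium dioxide O=[Se]=O; tert-butyl hydroperoxide CC(C)(C)OO
Why: Riley allylic oxidation (ene reaction, then [2,3]-sigmatropic shift) of the only electron-rich trisubstituted alkene occurs at the methyl group trans to the chain and should give the E-allylic alcohol, the electron-poor enoate alkene and the ketone being left.

Step 4
Reactants: 5 methyl (2E,4S)-4-Rh-7-oxooct-2-enoate
Product: 6 methyl (2E,4S)-4-Rs-7-oxooct-2-enoate
Conditions: TBDPSCl, imidazole, CH2Cl2, 0 °C to rt
Reagents that add atoms: tert-butyl(chloro)diphenylsilane CC(C)(C)[Si](Cl)(c1ccccc1)c1ccccc1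
Why: Silylation of the primary alcohol; the TBDPS ether is chosen to survive organometallics, mild acid, irradiation, base and tin hydride.

Step 5
Reactants: 7 3-bromocyclopent-2-en-1-one
Product: 8 7-bromo-1,4-dioxaspiro[4.4]non-6-ene
Conditions: Me3SiOCH2CH2OSiMe3, TMSOTf (cat.), CH2Cl2, −78 °C
Reagents that add atoms: 1,2-bis(trimethylsilyloxy)ethane C[Si](C)(C)OCCO[Si](C)(C)C
Why: TMSOTf-catalysed silyl-transfer acetalization is an aprotic, low-temperature ketalisation of enones that attacks the carbonyl carbon and should neither shift the double bond nor displace the vinylic bromide.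

Step 6
Reactants: 8 7-bromo-1,4-dioxaspiro[4.4]non-6-ene; 6 methyl (2E,4S)-4-Rs-7-oxooct-2-enoate
Product: 11 methyl (2E,4S)-7-(1,4-dioxaspiro[4.4]non-6-en-7-yl)-7-hydroxy-4-Rs-oct-2-enoate (both C7 epimers), via vinyllithium 9 (not isolated), via organocerium reagent 10 (not isolated)
Conditions: 8, t-BuLi (2 equiv), THF, −78 °C; CeCl3, −78 °C; then 6, −78 °C; aq. NH4Cl at −78 °C
Reagents that add atoms: none
Why: Bromine–lithium exchange and transmetalation give a weakly basic organocerium reagent that should add 1,2 to the methyl ketone in preference to the unsaturated ester and without enolisation; the new carbinol centre is remote and forms as both epimers, which does not matter.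

Step 7
Reactants: 11 methyl (2E,4S)-7-(1,4-dioxaspiro[4.4]non-6-en-7-yl)-7-hydroxy-4-Rs-oct-2-enoate
Product: 12 methyl (2E,4S)-7-hydroxy-7-(3-oxocyclopent-1-en-1-yl)-4-Rs-oct-2-enoate (both C7 epimers)
Conditions: PPTS, THF/H2O, rt to 40 °C
Reagents that add atoms: water O
Why: Mild acid hydrolysis of the allylic dioxolane unmasks the conjugated enone, so steps 6 and 7 together amount to the addition of a β-acylvinyl anion; the silyl ether and the tertiary alcohol should tolerate PPTS.

Step 8
Reactants: 12 methyl (2E,4S)-7-hydroxy-7-(3-oxocyclopent-1-en-1-yl)-4-Rs-oct-2-enoate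
Product: 13 methyl 11-hydroxy-11-methyl-4-oxo-8-Rs-tricyclo[5.4.0.0^1,5]undecane-6-carboxylate (cyclopentanone and cyclohexane cis-fused to the cyclobutane on opposite faces; CO2Me at C6 cis to C4 and trans to C8; H7 and H8 trans)
Conditions: hν (350 nm, Pyrex), degassed CH2Cl2 (0.005 M), 0 °C
Reagents that add atoms: none
Why: The excited cyclopentenone (triplet after intersystem crossing) bonds from its β-carbon to the alkene carbon next to the stereocentre, and the resulting 1,4-biradical closes; the closest known reaction type is the straight intramolecular enone–alkene [2+2] photocycloaddition of 3-alkenylcycloalk-2-enones with four-atom tethers. The cyclohexane closes first by 1,6-bonding (6-exo attack that leaves an ester-stabilised radical and an α-keto radical), the cyclobutane then by recombination of the 1,4-biradical; the crossed mode would need a seven-membered first closure. C7 is controlled by the existing allylic centre C8: in the chair-like folding of the tether the branched side chain is equatorial and the allylic C–H eclipses the alkene, so the enone should add to the alkene face anti to the side chain and give H7 trans to H8. C1 and C5 follow from geometric constraint, since the cyclopentanone and the new cyclohexane can only be cis-fused to the cyclobutane and therefore lie on opposite faces. C6 is fixed when the biradical closes, which should place the ester trans to the C8 branch (the E relationship of the enoate carried over); this centre remains epimerisable and is proofread in step 11. The step needs straight over crossed regioselectivity and face selectivity, and these are secured by the four-atom tether, the fully substituted carbinol carbon that favours folding, and the allylic stereocentre.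

Step 9
Reactants: 13 photoadduct keto ester
Product: 14 methyl 11-hydroxy-11-methyl-4-methylidene-8-Rs-tricyclo[5.4.0.0^1,5]undecane-6-carboxylate
Conditions: Ph3PCH3Br, KOt-Bu, THF, 0 °C
Reagents that add atoms: methyltriphenylphosphonium bromide C[P+](c1ccccc1)(c1ccccc1)c1ccccc1.[Br-]
Why: Wittig methylenation of the strained cyclopentanone is fast, whereas the cyclobutanecarboxylate is hard to enolise (exocyclic enolate on a four-membered ring), so C6 should keep its configuration.

Step 10
Reactants: 14 methylidene ester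
Product: 16 1-(11-hydroxy-11-methyl-4-methylidene-8-Rs-tricyclo[5.4.0.0^1,5]undecan-6-yl)pent-4-en-1-one, via Weinreb amide 15 (not isolated)
Conditions: MeNH(OMe)·HCl, i-PrMgCl, THF, −20 °C; then CH2=CHCH2CH2MgBr, −20 to 0 °C; aq. NH4Cl
Reagents that add atoms: N,O-dimethylhydroxylamine hydrochloride CNOC.Cl (atoms in 15 only); but-3-enylmagnesium bromide C=CCC[Mg]Br
Why: Ester-to-amide exchange with the magnesium amide followed by Grignard addition (Weinreb ketone synthesis) stops at the ketone because the chelated tetrahedral adduct collapses only on work-up.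

Step 11
Reactants: 16 pentenyl ketone
Product: 17 tetracyclic ketone in which C6–C(=O)–CH2–CH2–CH= is joined to C4 (cyclohept-4-en-1-one fused across C4, C5, C6 of the tricycle)
Conditions: second-generation Grubbs catalyst RuCl2(=CHPh)(H2IMes)(PCy3) (5 mol%), CH2Cl2 (0.002 M), 40 °C
Reagents that add atoms: none
Why: Ring-closing metathesis of the terminal vinyl group with the exocyclic methylene closes the seven-membered ring as an ordinary fused ring with a trisubstituted alkene, because the temporary cyclobutane holds C4 and the C6 acyl chain cis; only the C6 epimer with the acyl group cis to the cyclopentane can close, so the step proofreads C6 (the other epimer is recycled by base equilibration of ketone 16).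

Step 12
Reactants: 17 tetracyclic ketone
Product: 18 tetracyclic diene alcohol (C=O of 17 replaced by C=CH2)
Conditions: Ph3PCH3Br, KOt-Bu, THF/toluene, rt to 60 °C
Reagents that add atoms: methyltriphenylphosphonium bromide C[P+](c1ccccc1)(c1ccccc1)c1ccccc1.[Br-]
Why: Wittig methylenation installs the exocyclic methylene; the α-centre is now locked by the cis ring fusion and cannot epimerise.

Step 13
Reactants: 18 tetracyclic diene alcohol
Product: 19 methyl oxalate of 18
Conditions: KN(SiMe3)2, THF, −78 °C; ClC(O)CO2Me, −78 to 0 °C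
Reagents that add atoms: methyl chlorooxoacetate COC(=O)C(Cl)=O
Why: Acylation of the potassium alkoxide with the very reactive acid chloride gives the tertiary methyl oxalate, the usual radical precursor for tertiary alcohols that cannot form xanthates.

Step 14
Reactants: 19 methyl oxalate
Product: 20 O-TBDPS ether of the target
Conditions: Bu3SnH (slow addition), AIBN (cat.), toluene, 110 °C
Reagents that add atoms: none
Why: Barton–McCombie-type deoxygenation of the tertiary oxalate gives the tertiary radical at the carbinol carbon, whose cyclobutylcarbinyl ring opening (known for enone–alkene photoadducts) should cleave the cyclobutane bond exocyclic to the radical-bearing six-membered ring (quaternary carbon to the CH next to the ring alkene), giving the tetrasubstituted C=C and a secondary radical at the future bridge carbon that is twisted out of conjugation and is reduced there by the stannane; no stereocentre is made or touched.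

Step 15
Reactants: 20 O-TBDPS ether of the target
Product: 21 CNP0289180.1
Conditions: TBAF, THF, 0 °C to rt
Reagents that add atoms: none
Why: Fluoride cleavage of the silyl ether; nothing else in the molecule reacts with TBAF.

**Compound list**
1 | (S)-citronellal, (3S)-3,7-dimethyloct-6-enal | O=CC[C@@H](C)CCC=C(C)C | starting material
2 | methyl vinyl ketone (but-3-en-2-one) | CC(=O)C=C | starting material
3 | (2S)-2-[(2S)-6-methylhept-5-en-2-yl]-5-oxohexanal | CC(=O)CC[C@@H]([C@@H](C)CCC=C(C)C)C=O | intermediate
4 | methyl (2E,4S)-4-[(2S)-6-methylhept-5-en-2-yl]-7-oxooct-2-enoate | CC(=O)CC[C@@H]([C@@H](C)CCC=C(C)C)/C=C/C(=O)OC | intermediate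
5 | methyl (2E,4S)-4-[(2S,5E)-7-hydroxy-6-methylhept-5-en-2-yl]-7-oxooct-2-enoate | CC(=O)CC[C@@H]([C@@H](C)CC/C=C(\C)CO)/C=C/C(=O)OC | intermediate
6 | methyl (2E,4S)-4-[(2S,5E)-7-(tert-butyldiphenylsilyloxy)-6-methylhept-5-en-2-yl]-7-oxooct-2-enoate | CC(=O)CC[C@@H]([C@@H](C)CC/C=C(\C)CO[Si](c1ccccc1)(c1ccccc1)C(C)(C)C)/C=C/C(=O)OC | intermediate
7 | 3-bromocyclopent-2-en-1-one | O=C1CCC(Br)=C1 | starting material
8 | 7-bromo-1,4-dioxaspiro[4.4]non-6-ene | BrC1=CC2(CC1)OCCO2 | intermediate
9 | (1,4-dioxaspiro[4.4]non-6-en-7-yl)lithium | [Li]C1=CC2(CC1)OCCO2 | intermediate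
10 | dichloro(1,4-dioxaspiro[4.4]non-6-en-7-yl)cerium | Cl[Ce](Cl)C1=CC2(CC1)OCCO2 | intermediate
11 | methyl (2E,4S)-7-(1,4-dioxaspiro[4.4]non-6-en-7-yl)-7-hydroxy-4-Rs-oct-2-enoate, both C7 epimers | OC(C)(CC[C@@H]([C@@H](C)CC/C=C(\C)CO[Si](c1ccccc1)(c1ccccc1)C(C)(C)C)/C=C/C(=O)OC)C1=CC2(CC1)OCCO2 | intermediate
12 | methyl (2E,4S)-7-hydroxy-7-(3-oxocyclopent-1-en-1-yl)-4-Rs-oct-2-enoate, both C7 epimers | OC(C)(CC[C@@H]([C@@H](C)CC/C=C(\C)CO[Si](c1ccccc1)(c1ccccc1)C(C)(C)C)/C=C/C(=O)OC)C1=CC(=O)CC1 | intermediate
13 | methyl 11-hydroxy-11-methyl-4-oxo-8-Rs-tricyclo[5.4.0.0^1,5]undecane-6-carboxylate; five- and six-membered rings cis-fused to the cyclobutane on opposite faces, CO2Me cis to C4 and trans to C8, H7/H8 trans, both C11 epimers | O=C1CC[C@]23[C@H]1[C@H](C(=O)OC)[C@H]2[C@H]([C@@H](C)CC/C=C(\C)CO[Si](c4ccccc4)(c4ccccc4)C(C)(C)C)CCC3(C)O | intermediate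
14 | methyl 11-hydroxy-11-methyl-4-methylidene-8-Rs-tricyclo[5.4.0.0^1,5]undecane-6-carboxylate, configuration as 13 | C=C1CC[C@]23[C@H]1[C@H](C(=O)OC)[C@H]2[C@H]([C@@H](C)CC/C=C(\C)CO[Si](c4ccccc4)(c4ccccc4)C(C)(C)C)CCC3(C)O | intermediate
15 | N-methoxy-N-methyl amide corresponding to ester 14 (Weinreb amide) | C=C1CC[C@]23[C@H]1[C@H](C(=O)N(C)OC)[C@H]2[C@H]([C@@H](C)CC/C=C(\C)CO[Si](c4ccccc4)(c4ccccc4)C(C)(C)C)CCC3(C)O | intermediate
16 | 1-(11-hydroxy-11-methyl-4-methylidene-8-Rs-tricyclo[5.4.0.0^1,5]undecan-6-yl)pent-4-en-1-one, configuration as 13 | C=C1CC[C@]23[C@H]1[C@H](C(=O)CCC=C)[C@H]2[C@H]([C@@H](C)CC/C=C(\C)CO[Si](c4ccccc4)(c4ccccc4)C(C)(C)C)CCC3(C)O | intermediate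
17 | tetracyclic ketone: cyclohept-4-en-1-one fused across C4, C5, C6 of the tricycle of 14 (C6–CO–CH2–CH2–CH=C4), tertiary alcohol and Rs retained | O=C1CCC=C2CC[C@]34[C@H]2[C@H]1[C@H]3[C@H]([C@@H](C)CC/C=C(\C)CO[Si](c5ccccc5)(c5ccccc5)C(C)(C)C)CCC4(C)O | intermediate
18 | tetracyclic diene alcohol: 17 with C=O replaced by C=CH2 | C=C1CCC=C2CC[C@]34[C@H]2[C@H]1[C@H]3[C@H]([C@@H](C)CC/C=C(\C)CO[Si](c5ccccc5)(c5ccccc5)C(C)(C)C)CCC4(C)O | intermediate
19 | methyl oxalate (mixed oxalate diester) of tertiary alcohol 18 | C=C1CCC=C2CC[C@]34[C@H]2[C@H]1[C@H]3[C@H]([C@@H](C)CC/C=C(\C)CO[Si](c5ccccc5)(c5ccccc5)C(C)(C)C)CCC4(C)OC(=O)C(=O)OC | intermediate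
20 | O-tert-butyldiphenylsilyl ether of the target | C=C1CCC=C2CCC3=C(C)CC[C@@H]([C@@H](C)CC/C=C(\C)CO[Si](c4ccccc4)(c4ccccc4)C(C)(C)C)[C@@H]3[C@@H]1C2 | intermediate
21 | CNP0289180.1: (E)-2-methylhept-2-en-1-ol carrying at C6 the methylcyclohexene-fused methylidenebicyclo[4.4.1]undecene | C=C1CCC=C2CCC3=C(C)CC[C@@H]([C@@H](C)CC/C=C(\C)CO)[C@@H]3[C@@H]1C2 | target

**Step count and risks**
Total step count: 15. Longest linear sequence: 14 steps (steps 1–4 and 6–15; step 5 prepares the reagent).

Steps most likely to fail: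

Step 8. The excited enone may lose its energy to the conjugated ester (E/Z isomerisation) or abstract hydrogen from the tether before the slow 1,6-closure, so that conversion to the cycloadduct stalls. The fallback replaces the conjugated 2π partner by an isolated alkene at the alcohol oxidation level, which cannot accept triplet energy. It sets out from 11: i-Bu2AlH (toluene, −78 °C) should reduce the ester to the allylic alcohol ketal F1; PPTS in aqueous THF gives the hydroxy enone F2; irradiation as in step 8 gives the hydroxymethyl photoadduct F3 under the same tether and allylic-centre control; TEMPO/PhI(OAc)2 in aqueous MeCN oxidises the primary alcohol to the carboxylic acid F4; Me3SiCHN2 in MeOH/toluene returns to the route at 13.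

Step 14. Hydrogen transfer from the stannane to the tertiary radical may outrun ring opening, or the unstabilised ring-opened radical may rearrange (1,2-vinyl shift) before it is reduced. The fallback changes the order so that the ring-opened radical is an α-keto radical, at the price of a later bridgehead ring closure. It sets out from 13: ClC(O)CO2Me, DMAP, pyridine gives the oxalate F5; Bu3SnH/AIBN in toluene at 110 °C should open the cyclobutane to the bicyclic keto ester F6 (cycloheptanone fused to the methylcyclohexene); Ph3P=CH2 gives the methylidene ester F7; MeNH(OMe)·HCl/i-PrMgCl gives the Weinreb amide F8, and but-3-enylmagnesium bromide then gives the pentenyl ketone F9; ring-closing metathesis with the second-generation Grubbs catalyst at high dilution in toluene at 80 °C closes the bridgehead alkene to the bicyclo[4.4.1]undecenone F10; Ph3P=CH2 returns to the route at 20.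

Step 6 (with step 5). The bromo ketal may shift its double bond or decompose on preparation or lithiation, and the organometallic may attack the unsaturated ester. The fallback carries out the union at the alcohol oxidation level. It sets out from 7 and 6: NaBH4/CeCl3·7H2O in MeOH (Luche reduction) gives racemic 3-bromocyclopent-2-en-1-ol F11; Et3SiCl/imidazole gives the silyl ether F12; t-BuLi and then CeCl3 at −78 °C give the vinyllithium F13 and the organocerium reagent F14, which adds to 6 to give the silyl-protected adduct F15; PPTS in MeOH frees the diol F16; MnO2 in CH2Cl2 oxidises only the secondary allylic alcohol and returns to the route at 12.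

Further compounds
F1 | step 8 | (2E,4S)-7-(1,4-dioxaspiro[4.4]non-6-en-7-yl)-4-Rs-oct-2-ene-1,7-diol | OC(C)(CC[C@@H]([C@@H](C)CC/C=C(\C)CO[Si](c1ccccc1)(c1ccccc1)C(C)(C)C)/C=C/CO)C1=CC2(CC1)OCCO2
F2 | step 8 | 3-[(5S,6E)-2,8-dihydroxy-5-Rs-oct-6-en-2-yl]cyclopent-2-en-1-one | OC(C)(CC[C@@H]([C@@H](C)CC/C=C(\C)CO[Si](c1ccccc1)(c1ccccc1)C(C)(C)C)/C=C/CO)C1=CC(=O)CC1
F3 | step 8 | 11-hydroxy-6-(hydroxymethyl)-11-methyl-8-Rs-tricyclo[5.4.0.0^1,5]undecan-4-one, configuration as 13 | O=C1CC[C@]23[C@H]1[C@H](CO)[C@H]2[C@H]([C@@H](C)CC/C=C(\C)CO[Si](c4ccccc4)(c4ccccc4)C(C)(C)C)CCC3(C)O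
F4 | step 8 | 11-hydroxy-11-methyl-4-oxo-8-Rs-tricyclo[5.4.0.0^1,5]undecane-6-carboxylic acid, configuration as 13 | O=C1CC[C@]23[C@H]1[C@H](C(=O)O)[C@H]2[C@H]([C@@H](C)CC/C=C(\C)CO[Si](c4ccccc4)(c4ccccc4)C(C)(C)C)CCC3(C)O
F5 | step 14 | methyl oxalate of tertiary alcohol 13 | O=C1CC[C@]23[C@H]1[C@H](C(=O)OC)[C@H]2[C@H]([C@@H](C)CC/C=C(\C)CO[Si](c4ccccc4)(c4ccccc4)C(C)(C)C)CCC3(C)OC(=O)C(=O)OC
F6 | step 14 | bicyclic keto ester: methyl ester on the cycloheptanone ring fused to the methylcyclohexene bearing Rs | O=C1CCC2=C(C)CC[C@@H]([C@@H](C)CC/C=C(\C)CO[Si](c3ccccc3)(c3ccccc3)C(C)(C)C)[C@@H]2[C@@H](C(=O)OC)C1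
F7 | step 14 | methylidene analogue of F6 | C=C1CCC2=C(C)CC[C@@H]([C@@H](C)CC/C=C(\C)CO[Si](c3ccccc3)(c3ccccc3)C(C)(C)C)[C@@H]2[C@@H](C(=O)OC)C1
F8 | step 14 | N-methoxy-N-methyl amide corresponding to F7 | C=C1CCC2=C(C)CC[C@@H]([C@@H](C)CC/C=C(\C)CO[Si](c3ccccc3)(c3ccccc3)C(C)(C)C)[C@@H]2[C@@H](C(=O)N(C)OC)C1
F9 | step 14 | pent-4-enoyl ketone corresponding to F7 | C=C1CCC2=C(C)CC[C@@H]([C@@H](C)CC/C=C(\C)CO[Si](c3ccccc3)(c3ccccc3)C(C)(C)C)[C@@H]2[C@@H](C(=O)CCC=C)C1
F10 | step 14 | bicyclo[4.4.1]undecenone: compound 20 with C=O in place of the exocyclic C=CH2 | O=C1CCC=C2CCC3=C(C)CC[C@@H]([C@@H](C)CC/C=C(\C)CO[Si](c4ccccc4)(c4ccccc4)C(C)(C)C)[C@@H]3[C@@H]1C2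
F11 | step 6 | 3-bromocyclopent-2-en-1-ol (racemic) | OC1CCC(Br)=C1
F12 | step 6 | [(3-bromocyclopent-2-en-1-yl)oxy]triethylsilane (racemic) | CC[Si](CC)(CC)OC1CCC(Br)=C1
F13 | step 6 | [3-(triethylsilyloxy)cyclopent-1-en-1-yl]lithium | CC[Si](CC)(CC)OC1CCC([Li])=C1
F14 | step 6 | dichloro[3-(triethylsilyloxy)cyclopent-1-en-1-yl]cerium | CC[Si](CC)(CC)OC1CCC([Ce](Cl)Cl)=C1
F15 | step 6 | methyl (2E,4S)-7-hydroxy-4-Rs-7-[3-(triethylsilyloxy)cyclopent-1-en-1-yl]oct-2-enoate, mixture at both carbinol carbons | OC(C)(CC[C@@H]([C@@H](C)CC/C=C(\C)CO[Si](c1ccccc1)(c1ccccc1)C(C)(C)C)/C=C/C(=O)OC)C1=CC(O[Si](CC)(CC)CC)CC1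
F16 | step 6 | methyl (2E,4S)-7-hydroxy-7-(3-hydroxycyclopent-1-en-1-yl)-4-Rs-oct-2-enoate, mixture at both carbinol carbons | OC(C)(CC[C@@H]([C@@H](C)CC/C=C(\C)CO[Si](c1ccccc1)(c1ccccc1)C(C)(C)C)/C=C/C(=O)OC)C1=CC(O)CC1
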